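The earlier runs and the new flask come from a simulation with constants of no real substance; the scatter is artificial.

Ask what the end state of this flask must be, then how fast it comes.

| flask | starting material | partner | free catalyst | remark | time |
|---|---|---|---|---|---|
| Tuesday's | 0.35 M | 0.125 M | 38 mM | run made earlier |  |
| Sunday's | 0.55 M | 0.125 M | 38 mM | run made earlier |  |
| flask | 0.25 M | 0.125 M | 38 mM |  | 4.0 d |

- Tuesday's (time / d: starting material / %, target / %): 0.417: 66.8, 30.7; 0.833: 64.8, 35.7; 1.25: 64.3, 36.3; 2.50: 63.2, 36.5; 5.00: 65.6, 37.0
- Sunday's (time / d: starting material / %, target / %): 0.417: 79.5, 19.4; 0.833: 76.8, 23.0; 1.25: 77.6, 21.7; 2.50: 76.1, 22.8; 5.00: 76.8, 24.3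

(scatter of a reading: 1 percentage point)

* part of the starting material that has reacted at 4.0 d
* share of the unused partner that is free and not bound as idle adduct, at 4.0 d

- the earlier runs do not show how much of partner is bound; that part of a forecast is a guess

The target levels off in both runs. At 2.50 d Tuesday's run holds 0.128 M of target and Sunday's 0.125 M, beside a partner charge of 0.125 M in each, though their starting material differs. So I read one partner used per target formed. The flask holds less partner than starting material, which makes partner the limiting reagent there. I call c_max, the ceiling, the partner charge over the starting material charge.

Which given numbers must be good? A partner charge off by 12.5 mM moves the ceiling by 5 percentage points. A starting material charge too high by 25.0 mM moves it by 4.5 points. Time matters little once the level is reached: Tuesday's target gains 0.5 points from 2.50 d to 5.00 d, less than the scatter. Tuesday's target reads 36.3% at 1.25 d, within 0.7 points of its last reading, and I take the flask, with 0.25 M of starting material against Tuesday's 0.35 M, to reach its level by 4.0 d, a time 3.20 times as long. The free catalyst stands outside the ratio. So the two charges must be good: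

c_max = 0.125 M / 0.25 M = 50.0%

That ceiling, the partner charge over the starting material charge, is my c, the part reacted, at 4.0 d. For fr I reckon no number, since the runs do not show binding.

The forecast gives 49.8% and 50%, calling the second “this is a guess”.

The flask gives 50.0% for c and 65.6% for fr.

    catalyst intermediate B ⇌ released group + catalyst intermediate C (K = 1.60 M, k = 0.0178 /min)
    catalyst intermediate C → free catalyst + target (k = 0.0305 /min)
    partner + free catalyst ⇌ catalyst intermediate A (K = 14.0 /M, k = 7.39 /M/min)
    starting material + catalyst intermediate A → catalyst intermediate B (k = 0.111 /M/min)
    partner + released group ⇌ idle adduct, settled at all times (K = 4.20 /M)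

At 4.00 d the flask has less partner left than starting material, 0% against 50% of charge. The tying up of partner as idle adduct leaves c unchanged. In the neighbouring flask with 0.050 M of partner, the same reckoning gives a ceiling of 20.0%. That flask gives 20.0% for c, with 0% of its partner left and 80% of its charged starting material still there, unbound.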